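Assumption: the target has no stereocentre and no configurationally stable axis (the diaryl ether rotates freely), so it is achiral; no step needs stereocontrol and none creates a stereocentre.

**Retrosynthetic overview**
1. The target is traced back to its MOM ether; acid deprotection is the last step.
2. Key disconnection: the diaryl ether C–O bond, cut to an ortho C–H of MOM-protected 3,4,5-tribromophenol (both ortho C–H are equivalent) and the O–H of 3,5-dibromo-2-methoxyphenol. It is closed by C–H magnesiation and copper-mediated oxidative C–O coupling (the new step).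
3. MOM-protected 3,4,5-tribromophenol comes from 3,4,5-tribromophenol, made from 1,2,3-tribromobenzene by sterically controlled C–H borylation and oxidation.
4. 3,5-Dibromo-2-methoxyphenol comes from 3,5-dibromosalicylaldehyde by O-methylation and Baeyer–Villiger oxidation.
5. No ring is formed: both benzene rings and all five bromines come with the starting materials; ring B is prepared first, ring A second, and they are joined in the penultimate step.

**Route**

Step 1
Reactants: 1 1,2,3-tribromobenzene
Product: 2 2-(3,4,5-tribromophenyl)-4,4,5,5-tetramethyl-1,3,2-dioxaborolane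
Conditions: B2pin2 (0.6 equiv), [Ir(OMe)(cod)]2 (1.5 mol%), dtbpy (3 mol%), THF, 80 °C
Reagents that add atoms: bis(pinacolato)diboron, CC1(C)OB(OC1(C)C)B1OC(C)(C)C(C)(C)O1
Why: Iridium-catalysed aromatic C–H borylation is governed by sterics, and C5–H is the only C–H of 1 without an ortho substituent, so boron enters there while the C–Br bonds are left untouched.

Step 2
Reactants: 2 2-(3,4,5-tribromophenyl)-4,4,5,5-tetramethyl-1,3,2-dioxaborolane
Product: 3 3,4,5-tribromophenol
Conditions: 30% aq H2O2, NaOH, THF, 0 °C to rt; then aq HCl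
Reagents that add atoms: hydrogen peroxide, OO
Why: Boronate ipso-oxidation: hydroperoxide adds to boron and the aryl group migrates from B to O, so C–B becomes C–OH at the same carbon.

Step 3
Reactants: 3 3,4,5-tribromophenol
Product: 4 1,2,3-tribromo-5-(methoxymethoxy)benzene
Conditions: NaH, THF, 0 °C; MOMCl, 0 °C to rt
Reagents that add atoms: chloromethyl methyl ether, COCCl
Why: Williamson-type O-alkylation of the acidic, unhindered phenoxide with the reactive α-chloro ether gives the MOM acetal, which later acts as ortho-directing group and is acid-labile.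

Step 4
Reactants: 5 3,5-dibromo-2-hydroxybenzaldehyde
Product: 6 3,5-dibromo-2-methoxybenzaldehyde
Conditions: MeI, K2CO3, DMF, rt
Reagents that add atoms: iodomethane, CI
Why: Williamson ether synthesis: carbonate deprotonates the acidic salicylaldehyde OH and the phenoxide is methylated by SN2 on MeI.

Step 5
Reactants: 6 3,5-dibromo-2-methoxybenzaldehyde
Product: 8 3,5-dibromo-2-methoxyphenol, via aryl formate 7 (not isolated)
Conditions: mCPBA, CH2Cl2, 40 °C; then K2CO3 (cat.), MeOH, rt
Reagents that add atoms: meta-chloroperoxybenzoic acid, OOC(=O)c1cccc(Cl)c1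
Why: Baeyer–Villiger oxidation of an ortho-alkoxybenzaldehyde goes with aryl migration (Dakin-type) to the aryl formate, which mild methanolysis cleaves to the phenol.

Step 6
Reactants: 4 1,2,3-tribromo-5-(methoxymethoxy)benzene; 8 3,5-dibromo-2-methoxyphenol
Product: 13 1,2,3-tribromo-4-(3,5-dibromo-2-methoxyphenoxy)-5-(methoxymethoxy)benzene, via lithium aryloxide 9 (not isolated), via arylmagnesium chloride 10 (not isolated), via arylcopper 11 (not isolated), via lithium aryl(aryloxy)cuprate 12 (not isolated)
Conditions: i) 8 (1.2 equiv), LiHMDS, THF, −78 to 0 °C; ii) 4, TMPMgCl·LiCl (1.1 equiv), THF, −30 °C, then CuCl·2LiCl (1.1 equiv), −50 °C, then the solution of 9, −50 °C; iii) 3,3',5,5'-tetra-tert-butyl-4,4'-diphenoquinone (1.2 equiv), −78 to −20 °C; aq NH4Cl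
Reagents that add atoms: none
Why: Proposed new method: directed C–H magnesiation followed by oxidative C–O coupling of a heteroleptic aryl(aryloxy)cuprate. The only ring C–H of 4 lies between the OMOM director and a bromine (both ortho positions are equivalent), so TMPMgCl·LiCl should give one arylmagnesium, which is expected to be stable to aryne formation at −30 °C. Mg-to-Cu exchange and the lithium aryloxide 9 should give a Posner-type heterocuprate. The diphenoquinone is a two-electron acceptor with no leaving group, chosen so that free aryloxide cannot consume it by substitution; it should oxidise the cuprate to an aryl–Cu(III)–aryloxide, which reductively eliminates the diaryl ether, the same elementary step as in Chan–Lam coupling, favoured here by the electron-poor aryl on copper. The two ortho substituents should block biaryl homocoupling, and the low temperature should keep copper away from the five C–Br bonds. The closest known reactions are the chloranil-mediated oxidative amination of lithium amidocuprates and the Chan–Lam O-arylation of phenols.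

Step 7
Reactants: 13 1,2,3-tribromo-4-(3,5-dibromo-2-methoxyphenoxy)-5-(methoxymethoxy)benzene
Product: 14 3,4,5-tribromo-2-(3,5-dibromo-2-methoxyphenoxy)phenol
Conditions: conc. HCl (cat.), MeOH/THF, 50 °C
Reagents that add atoms: none
Why: Acid-catalysed acetal cleavage (MOM deprotection) through the methoxymethyl oxocarbenium ion, trapped by methanol, frees the phenol without touching the aryl methyl ether, the diaryl ether or the C–Br bonds.

**Compound list**
1 | 1,2,3-tribromobenzene | Brc1cccc(Br)c1Br | starting material
2 | 2-(3,4,5-tribromophenyl)-4,4,5,5-tetramethyl-1,3,2-dioxaborolane | CC1(C)OB(OC1(C)C)c1cc(Br)c(Br)c(Br)c1 | intermediate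
3 | 3,4,5-tribromophenol | Oc1cc(Br)c(Br)c(Br)c1 | intermediate
4 | 1,2,3-tribromo-5-(methoxymethoxy)benzene | COCOc1cc(Br)c(Br)c(Br)c1 | intermediate
5 | 3,5-dibromo-2-hydroxybenzaldehyde | O=Cc1cc(Br)cc(Br)c1O | starting material
6 | 3,5-dibromo-2-methoxybenzaldehyde | COc1c(Br)cc(Br)cc1C=O | intermediate
7 | 3,5-dibromo-2-methoxyphenyl formate | COc1c(Br)cc(Br)cc1OC=O | intermediate
8 | 3,5-dibromo-2-methoxyphenol | COc1c(Br)cc(Br)cc1O | intermediate
9 | lithium 3,5-dibromo-2-methoxyphenolate | [Li+].COc1c(Br)cc(Br)cc1[O-] | intermediate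
10 | [2,3,4-tribromo-6-(methoxymethoxy)phenyl]magnesium chloride | COCOc1cc(Br)c(Br)c(Br)c1[Mg]Cl | intermediate
11 | [2,3,4-tribromo-6-(methoxymethoxy)phenyl]copper(I) | COCOc1cc(Br)c(Br)c(Br)c1[Cu] | intermediate
12 | lithium (3,5-dibromo-2-methoxyphenolato)[2,3,4-tribromo-6-(methoxymethoxy)phenyl]cuprate(I) | [Li+].COCOc1cc(Br)c(Br)c(Br)c1[Cu-]Oc1cc(Br)cc(Br)c1OC | intermediate
13 | 1,2,3-tribromo-4-(3,5-dibromo-2-methoxyphenoxy)-5-(methoxymethoxy)benzene | COCOc1cc(Br)c(Br)c(Br)c1Oc1cc(Br)cc(Br)c1OC | intermediate
14 | 3,4,5-tribromo-2-(3,5-dibromo-2-methoxyphenoxy)phenol | COc1c(Br)cc(Br)cc1Oc1c(O)cc(Br)c(Br)c1Br | target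

**Totals**
Total step count: 7. Longest linear sequence: 5 steps (steps 1, 2, 3, 6, 7).

**Steps most likely to fail, with fallbacks**

Step 6 (the proposed new coupling; risks are incomplete cuprate formation, protonation back to 4, or unproductive oxidation). The fallback uses known chemistry, sets out from 4 and comes back at 13. Compound 4 is magnesiated as in step 6 to 10, which is quenched with B(OMe)3 to dimethyl [2,3,4-tribromo-6-(methoxymethoxy)phenyl]boronate F1 and oxidised in the same pot (H2O2, NaOH) to 2,3,4-tribromo-6-(methoxymethoxy)phenol F2. The phenoxide of F2 then displaces fluoride from commercial 2,4-dibromo-6-fluorobenzaldehyde F3 (K2CO3, DMAc, 100 °C, SNAr) to give 2,4-dibromo-6-[2,3,4-tribromo-6-(methoxymethoxy)phenoxy]benzaldehyde F4. Baeyer–Villiger oxidation (mCPBA, NaHCO3, CH2Cl2) gives 2,4-dibromo-6-[2,3,4-tribromo-6-(methoxymethoxy)phenoxy]phenyl formate F5, methanolysis (K2CO3, MeOH) gives 2,4-dibromo-6-[2,3,4-tribromo-6-(methoxymethoxy)phenoxy]phenol F6, and O-methylation (MeI, K2CO3, DMF) gives 13. Here the ether bond is made by classical addition–elimination and the methoxy oxygen of ring A is introduced afterwards from the aldehyde.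

Step 5 (risk: hydride instead of aryl migration on this electron-poor aldehyde, giving the benzoic acid). The fallback sets out from 6 and comes back at 8. MeMgBr is added to 6 (THF, −78 °C) to give racemic 1-(3,5-dibromo-2-methoxyphenyl)ethan-1-ol F7, which Dess–Martin periodinane oxidises to 1-(3,5-dibromo-2-methoxyphenyl)ethan-1-one F8. Baeyer–Villiger oxidation of this ketone with CF3CO3H, where hydride migration is impossible and aryl migrates in preference to methyl, gives 3,5-dibromo-2-methoxyphenyl acetate F9, and K2CO3/MeOH gives 8.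

Step 1 (risk: sluggish borylation of the electron-poor, crowded arene or competing C–Br activation). No known reaction functionalises C5 of 1 selectively other than this type of C–H activation, so this fallback does not set out from a numbered compound. It replaces starting material 1 and comes back to the route at 3, bypassing 2. Commercial 3,4,5-tribromoaniline F10 is diazotised (NaNO2, H2SO4/AcOH, 0–5 °C) to 3,4,5-tribromobenzenediazonium hydrogen sulfate F11, and copper-mediated hydroxy-dediazoniation (Cu2O, aq Cu(NO3)2, rt) gives 3.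

**Further compounds**
F1 | step 6 | dimethyl [2,3,4-tribromo-6-(methoxymethoxy)phenyl]boronate | COCOc1cc(Br)c(Br)c(Br)c1B(OC)OC
F2 | step 6 | 2,3,4-tribromo-6-(methoxymethoxy)phenol | COCOc1cc(Br)c(Br)c(Br)c1O
F3 | step 6 | 2,4-dibromo-6-fluorobenzaldehyde | O=Cc1c(F)cc(Br)cc1Br
F4 | step 6 | 2,4-dibromo-6-[2,3,4-tribromo-6-(methoxymethoxy)phenoxy]benzaldehyde | COCOc1cc(Br)c(Br)c(Br)c1Oc1cc(Br)cc(Br)c1C=O
F5 | step 6 | 2,4-dibromo-6-[2,3,4-tribromo-6-(methoxymethoxy)phenoxy]phenyl formate | COCOc1cc(Br)c(Br)c(Br)c1Oc1cc(Br)cc(Br)c1OC=O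
F6 | step 6 | 2,4-dibromo-6-[2,3,4-tribromo-6-(methoxymethoxy)phenoxy]phenol | COCOc1cc(Br)c(Br)c(Br)c1Oc1cc(Br)cc(Br)c1O
F7 | step 5 | 1-(3,5-dibromo-2-methoxyphenyl)ethan-1-ol (racemic) | COc1c(Br)cc(Br)cc1C(C)O
F8 | step 5 | 1-(3,5-dibromo-2-methoxyphenyl)ethan-1-one | COc1c(Br)cc(Br)cc1C(C)=O
F9 | step 5 | 3,5-dibromo-2-methoxyphenyl acetate | COc1c(Br)cc(Br)cc1OC(C)=O
F10 | step 1 | 3,4,5-tribromoaniline | Nc1cc(Br)c(Br)c(Br)c1
F11 | step 1 | 3,4,5-tribromobenzenediazonium hydrogen sulfate | N#[N+]c1cc(Br)c(Br)c(Br)c1.OS(=O)(=O)[O-]
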